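Examiner: You read the new flasks at 12 min. What is still there to react by then?

Candidate: Incoming ligand, so I follow that first. Here is the problem:

common to all: starting complex 0.020 M
- violet: incoming ligand 0.011 equiv; run made earlier
- grey: incoming ligand 0.11 equiv; run made earlier
- blue: incoming ligand 0.97 equiv; run made earlier
- Tuesday's: incoming ligand 0.0120 equiv; time 12 min
- Sunday's: incoming ligand 0.0400 equiv; time 12 min
- Wednesday's: incoming ligand 0.120 equiv; time 12 min
- Friday's: incoming ligand 0.300 equiv; time 12 min
- Monday's: incoming ligand 1.00 equiv; time 12 min

| run | time / min | complex with one exchanged / % | starting complex / % |
|---|---|---|---|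
| violet | 2.00 | 0 | 100 |
| violet | 4.00 | 1 | 96 |
| violet | 6.00 | 1 | 101 |
| violet | 8.00 | 0 | 97 |
| grey | 2.00 | 4 | 101 |
| grey | 4.00 | 1 | 95 |
| grey | 6.00 | 1 | 91 |
| grey | 8.00 | 5 | 88 |
| blue | 0.667 | 8 | 91 |
| blue | 1.50 | 14 | 83 |
| blue | 4.00 | 26 | 63 |
| blue | 8.00 | 36 | 44 |

(each reading ± 2 percentage points)

- the earlier runs were read with a standard deviation of 2 percentage points
- a reading or a percentage of complex with one exchanged counts all its forms, free or not
- "hardly changes" means that all values lie within two and a half points (for a concentration: within two and a half percent of the largest)

1. amount of complex with one exchanged at the end, in percent of the starting complex charged for Tuesday's, Sunday's, Wednesday's, Friday's, Monday's, in this order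
2. the course of these numbers from the first flask to the last (falls, then rises / hardly changes / rises all the way / rises, then falls / falls all the way)

Examiner: Define your terms.

Candidate: Let m be the starting complex as a fraction of its charge, and x the incoming ligand as a fraction of its own charge. I take each exchange to use one ligand. If the first exchange goes as m times x times the ligand charge in equivalents, then x loses the same fraction per minute at any charge while m stays near one. That is pseudo-first-order decay with the starting complex in excess.

Examiner: Give it a number, in powers of ten.

Candidate: The ligand clock is the decades of x lost per minute while m stays near one. The blue run at 1.50 min has m = 83%, so log10(1/m) divided by time and equivalents gives 0.0556 min⁻¹. It is a reading: a scatter of 2 percentage points sits on a loss of 17.0%. Over 12 min that is 0.667 decades, so I expect 21.5% of the ligand left in Tuesday's and Sunday's flasks.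

Examiner: The weak spot: the grey run lost 12.0% of its starting complex by 8.00 min, yet your clock has it using 0.0705 equivalents.

Candidate: Yes, that is 1.70 starting complexes gone per ligand used, with little complex with one exchanged on show. Either the ligand returns or each one takes out more than one starting complex, and these readings don't separate the two. My reckoning keeps the ligand used up.

Examiner: And the row?

Candidate: With the same x(t) in Tuesday's and Sunday's flasks, and if complex with one exchanged has the same lifetime in both, the amount should scale with the charge, a log-log slope of one. So Sunday's over Tuesday's should be 3.33.

The forecast differs on the ligand: “The runs point to a ligand that is recycled rather than used up.” It gives 0.25%, 0.75%, 3%, 11% and 41%, so rises all the way.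

The flasks give 0.211%, 0.712%, 2.20%, 8.12% and 43.9%, so rises all the way.

    starting complex + incoming ligand → leaving ligand + complex with one exchanged (k = 6.40 L mol⁻¹ min⁻¹)
    complex with one exchanged + incoming ligand → leaving ligand + complex with two exchanged (k = 0.680 L mol⁻¹ min⁻¹)
    complex with two exchanged + incoming ligand → leaving ligand + complex with three exchanged (k = 3.70 L mol⁻¹ min⁻¹)
    complex with three exchanged + incoming ligand → leaving ligand + complex with four exchanged (k = 0.710 L mol⁻¹ min⁻¹)
    crystals ⇌ complex with one exchanged, rate k5*(cs5 - [complex with one exchanged]) while solid is left; crystals form when [complex with one exchanged] > cs5 (solubility = 1.10 mM, k = 2.70 min⁻¹)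
    starting complex + complex with one exchanged → side product (k = 9.10 L mol⁻¹ min⁻¹)
    complex with one exchanged → over-reaction product (k = 0.0660 min⁻¹)

On Tuesday's flask the clock's 21.5% stands against 22% of the ligand left at 12.0 min. On Monday's flask, with the clock slowed by the mean of m at start and end, it gives 35.8% against 41%. Sunday's over Tuesday's comes to 3.37 against the charge ratio of 3.33, but from Friday's to Monday's the amount climbs faster than the charge. Monday's height has two reasons acting together, the ceiling of 1.1 mM on dissolved complex with one exchanged and the reading being taken at 12.0 min and not ten times later: Monday's holds 43.9%, against 18.5% without the ceiling and 21.2% at 120 min.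

The data come from a simulation from invented constants; scatter was added.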